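## The problem

The target 23 is a flavone: ring A is fused to the pyranone ring C, and ring B sits on C2. It has no stereocenter, so the difficulty is purely positional. Ring A carries oxygen on every free carbon in the order C5 OH, C6 OMe, C7 OH, C8 OMe; C3 bears a methoxyl; ring B is 2',4'-dihydroxy-5'-methoxy. Four methyl ethers therefore stand beside four free phenols, and two of these phenols (O5, O7) flank the C6 methoxyl. Selective demethylation cannot distinguish them, so the phenols must travel as benzyl ethers and each methyl group must be placed deliberately. The free tetraphenol, with a 5,8-dioxygenated ring A, is sensitive to air in base, and the pyranone opens under strong alkoxide; the phenols are therefore unveiled last, by neutral hydrogenolysis. The bond-forming problem is the ring fusion: the carbonyl carbon C4 and the oxygen O1 must be attached to the neighbouring carbons C4a and C8a of an otherwise fully oxygenated ring. An aryne offers exactly this 1,2-relationship, and the oxygen on C5, next to C4a, can decide which aryne carbon receives oxygen and which receives carbon, provided that C8, next to C8a, still carries hydrogen at that stage. The only stereochemical element on the way, the double-bond geometry of the cinnamic acid 16 and the chalcone 18, vanishes when ring C closes.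

## Retrosynthesis

**23 from 22.** The last bonds made are the O–H bonds at O7, O2' and O4', so the three benzyl ethers of 22 are cut. Benzyl is preferred to silyl, acetal or acyl protection because it survives fluoride at 125 °C, butyllithium, methoxide and MgBr2, and leaves under neutral conditions that touch neither the methyl ethers nor the pyranone. The forward step only has to spare the C2=C3 bond, which as a tetrasubstituted vinylogous ester is slow to hydrogenate.

**22 from 21 and 20.** The C8–O bond is cut next, first to the C8–I bond of 21 and then to the C8–H bond of 20. This is the debt left by the key step, which needs hydrogen at C8. An aryne with oxygen on both flanks would lose its regiocontrol, so C8 cannot be oxygenated earlier. Iodination followed by copper-mediated methanolysis is preferred to a direct persulfate hydroxylation because both steps are site-specific and the methoxyl arrives already methylated. C8 is the only free position of ring A and is para to the free 5-hydroxyl, whereas the open positions of ring B belong to an etherified ring attached to the electron-poor pyranone. In methoxide the 5-phenoxide shields the pyranone from ring opening. Should opening and reclosure through O5 occur, it would only exchange C6 and C8, which end as the same two methoxyls.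

**20 from 19.** The O5–H bond is traced back to the O5 benzyl ether of 19. Of the four benzyl ethers only this one is peri to the C4 carbonyl, so a chelating Lewis acid with a nucleophilic counter-ion can remove it alone. Carrying O5 under a different protecting group would make ring A unsymmetrical much earlier; as planned, phenol 6 keeps a mirror plane until it is brominated.

**19 from 18.** Ring C is opened at O1–C2, giving the 2'-hydroxychalcone 18. Cutting here, and not at C2–C3 or C3–C4, is what the key step dictates: it delivers the free C8a hydroxyl and the complete C4–C3–C2 chain with ring B. The forward reaction must close the ring and remove two hydrogens in one operation. An iodine-mediated oxidative cyclisation does both, and it erases the alkene geometry.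

**18 from 10 and 16 via 17.** Two bonds of 18 are cut together: O–C8a and C4a–C4. This returns the aryne 17, released from the o-silylaryl triflate 10, and the α-methoxycinnamic acid 16. Friedel–Crafts or Hoesch acylation of phenol 6, or a Lewis-acid Fries rearrangement, would make only the C–C bond and would need acids that strip benzyl ethers and attack the enol ether. A Claisen–Schmidt route would need the hindered ω-methoxyacetophenone first. The aryne cut joins two halves of similar size, and the acid already holds C4, C3 with its methoxyl, and C2 with ring B. The forward reaction must add the carboxylate oxygen to the aryne carbon remote from the C5 benzyloxy group and then transfer the acyl group to the carbon next to it.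

**10 from 1.** The C–Si and O–Tf bonds of 10 are cut back to the bromophenol 7 (through 8 and 9), and the C–Br bond to phenol 6. Because 6 is symmetrical, bromination can give only one ortho isomer. The phenolic C–O bond of 6 is derived from the formyl group of aldehyde 4 (through formate 5), and 4 from the commercial ester 1 through 3 and 2. The ester route is chosen because 1 already has the 4-methoxyl distinguished from the two flanking hydroxyls.

**16 from 11 and 14.** The C2=C3 double bond of 16 is cut to aldehyde 13 and methyl methoxyacetate 14 (through ester 15); the condensation places the aryl group trans to the carboxyl. The 5-methoxyl of 13 is cut to the C–Br bond of 12, and the benzyl ethers of 12 to the bromo dihydroxy aldehyde 11. This is shorter than building the 2,4,5-oxygenation pattern by formylation of a trioxygenated benzene.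

## Roads not taken

**Alternative 1: anodic closure of ring C.** The cut is O1–C2, made by oxidation of a saturated precursor. The α-methoxydihydrochalcone A2, 1-[4,6-bis(benzyloxy)-2-hydroxy-3,5-dimethoxyphenyl]-3-[2-(benzyloxy)-4-hydroxy-5-methoxyphenyl]-2-methoxypropan-1-one, would be electrolysed at constant current (graphite anode, LiClO4 in acetonitrile, 2,6-lutidine). Two-electron oxidation of the ring B phenol makes the benzylic carbon electrophilic, and the C8a hydroxyl captures it to give the 3-methoxyflavanone A1, 5,7-bis(benzyloxy)-2-[2-(benzyloxy)-4-hydroxy-5-methoxyphenyl]-3,6,8-trimethoxychroman-4-one.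

- Merits: ring A arrives with all four oxygens, so no late chemistry at C8 is needed, and the oxidant is the electrode. In this respect it is better than the chosen plan.
- Weak points: A2 needs ring B with a free 4'-hydroxyl beside a protected 2'-oxygen, which costs extra protecting-group steps. A2 also holds a second free phenol on the penta-oxygenated ring A, which should oxidise at least as easily as the ring B phenol. The oxidised ring B intermediate has an acidic hydrogen next to the ketone and can tautomerise to a chalcone instead of being trapped. A1 is a flavanone and needs a separate dehydrogenation. The aryl ketone must be built on a fully substituted ring A.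
- Comparison: the chosen plan pays three steps for C8 (steps 12 to 14). Against this it has a ring A made from a symmetrical phenol and a union whose regiochemistry rests on one substituent, with no competing oxidation site.

**Alternative 2: polyketide-type Claisen closure of ring A.** The cut is the C4a–C5 bond (equivalently C4a–C8a), so ring A is made from an open chain. The triketo ester A4, methyl (Z)-9-[2,4-bis(benzyloxy)-5-methoxyphenyl]-2,4,8-trimethoxy-3,5,7-trioxonon-8-enoate, would be treated with KOH in methanol. The C6 carbanion attacks the ester carbonyl and the ring enolises to the chalcone A3, (Z)-3-[2,4-bis(benzyloxy)-5-methoxyphenyl]-2-methoxy-1-(2,4,6-trihydroxy-3,5-dimethoxyphenyl)prop-2-en-1-one.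

- Merits: A3 has a symmetrical ring A with both methoxyls in place and O5 and O7 already free. The endgame would be only oxidative cyclisation and hydrogenolysis, clearly shorter than the chosen one, with no selective debenzylation and no C–H functionalisation.
- Weak points: everything is shifted into A4. A chain with three ketones, an ester, two α-methoxy carbons and a Michael acceptor has several acidic sites. Aldol closure from C2 onto the C7 ketone, lactonisation to pyranones, retro-Claisen cleavage by hydroxide and conjugate addition to the enone all compete with the desired Claisen mode. Nothing in the structure favours the desired mode over the others. Assembly of A4 by repeated acylation of α-alkoxy ketone enolates would be long and would pass through unstable intermediates.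
- Comparison: the chosen plan has the longer endgame. Against this it has shelf-stable aromatic intermediates throughout and a key step whose selectivity is set by substrate structure and does not depend on reaction conditions.

**Alternative 3: copper-mediated enolate O-arylation.** The cut is O1–C8a. The 2-methoxy-1,3-diketone A6, 1-[4-(benzyloxy)-2,6-dibromo-3,5-dimethoxyphenyl]-3-[2,4-bis(benzyloxy)-5-methoxyphenyl]-2-methoxypropane-1,3-dione, would be cyclised with CuI, 1,10-phenanthroline and K3PO4. The enolate oxygen displaces one ortho bromine and gives the 5-bromoflavone A5, 7-(benzyloxy)-2-[2,4-bis(benzyloxy)-5-methoxyphenyl]-5-bromo-3,6,8-trimethoxy-4H-chromen-4-one.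

- Merits: ring A of A6 is symmetrical, so either bromine gives the same product. The C8 methoxyl is present from the start, and the flavone forms directly at the right oxidation level, without the oxidative cyclisation of step 11.
- Weak points: the bromine to be displaced is flanked on both sides and sits on an electron-rich ring. The enolate is that of a fully substituted α-methoxy diketone with low enol content. The remaining C5 bromine must still be turned into a hydroxyl by a second metal-mediated C–O coupling at a hindered peri position before hydrogenolysis, which would otherwise remove it. A6 requires a hexasubstituted benzoyl unit and a hindered C-acylation.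
- Comparison: the late halogen-to-oxygen exchange is not avoided, only moved from C8 to C5, and the step count is about the same as for the chosen plan. The chosen plan has a simpler ring A building block and forms two bonds in the step that joins the halves.

Key step: step 10

Assumption: 11 is taken as a purchasable compound. The acid 16 is drawn as the Z isomer, the one favoured thermodynamically, although either geometry would serve because the double bond ends inside ring C.

## Route

Step 1
Reactants: 1 methyl 3,5-dihydroxy-4-methoxybenzoate
Product: 2 methyl 3,5-bis(benzyloxy)-4-methoxybenzoate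
Conditions: BnBr, K2CO3, DMF, 60 °C
Reagents that add atoms: benzyl bromide, BrCc1ccccc1
Why: Williamson ether synthesis; both phenols are alkylated by carbonate and benzyl bromide while the methyl ester is inert.

Step 2
Reactants: 2 methyl 3,5-bis(benzyloxy)-4-methoxybenzoate
Product: 3 [3,5-bis(benzyloxy)-4-methoxyphenyl]methanol
Conditions: LiAlH4, THF, 0 °C to rt
Reagents that add atoms: none
Why: Hydride reduction of an aryl ester to the benzylic alcohol; aryl benzyl and methyl ethers are not touched.

Step 3
Reactants: 3 [3,5-bis(benzyloxy)-4-methoxyphenyl]methanol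
Product: 4 3,5-bis(benzyloxy)-4-methoxybenzaldehyde
Conditions: activated MnO2, CH2Cl2, rt
Reagents that add atoms: none
Why: Heterogeneous oxidation of a benzylic alcohol with MnO2 stops at the aldehyde and leaves the electron-rich ring alone.

Step 4
Reactants: 4 3,5-bis(benzyloxy)-4-methoxybenzaldehyde
Product: 6 3,5-bis(benzyloxy)-4-methoxyphenol, via 3,5-bis(benzyloxy)-4-methoxyphenyl formate 5 (not isolated)
Conditions: mCPBA, CH2Cl2, 0 °C to rt; then K2CO3, MeOH, rt
Reagents that add atoms: 3-chloroperoxybenzoic acid (mCPBA), O=C(OO)c1cccc(Cl)c1
Why: Baeyer–Villiger (Dakin-type) oxidation; the trialkoxyaryl group with its para methoxyl migrates in preference to hydrogen, as in the known conversion of 3,4,5-trialkoxybenzaldehydes to the phenols, and the formate is methanolysed in the same flask.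

Step 5
Reactants: 6 3,5-bis(benzyloxy)-4-methoxyphenol
Product: 7 3,5-bis(benzyloxy)-2-bromo-4-methoxyphenol
Conditions: NBS (1.0 equiv), CH2Cl2, −78 °C to 0 °C
Reagents that add atoms: N-bromosuccinimide, O=C1CCC(=O)N1Br
Why: Electrophilic bromination of a phenol; the para position is blocked and the two ortho positions are equivalent, so one equivalent at low temperature should give a single monobromide.

Step 6
Reactants: 7 3,5-bis(benzyloxy)-2-bromo-4-methoxyphenol
Product: 10 3,5-bis(benzyloxy)-4-methoxy-2-(trimethylsilyl)phenyl trifluoromethanesulfonate, via [3,5-bis(benzyloxy)-2-bromo-4-methoxyphenoxy]trimethylsilane 8 (not isolated), via lithium 3,5-bis(benzyloxy)-4-methoxy-2-(trimethylsilyl)phenolate 9 (not isolated)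
Conditions: HMDS, THF, 65 °C, then evaporation; n-BuLi, THF, −100 °C to −80 °C; Tf2O, −100 °C to rt
Reagents that add atoms: hexamethyldisilazane, C[Si](C)(C)N[Si](C)(C)C; trifluoromethanesulfonic anhydride, O=S(=O)(OS(=O)(=O)C(F)(F)F)C(F)(F)F
Why: Standard one-flask route to o-silylaryl triflates: O-silylation, bromine–lithium exchange, retro-Brook 1,3 O-to-C silyl shift and triflation of the phenoxide; exchange at −100 °C is much faster than deprotonation of the benzyl ethers.

Step 7
Reactants: 11 5-bromo-2,4-dihydroxybenzaldehyde
Product: 12 2,4-bis(benzyloxy)-5-bromobenzaldehyde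
Conditions: BnBr, K2CO3, DMF, 70 °C
Reagents that add atoms: benzyl bromide, BrCc1ccccc1
Why: Williamson ether synthesis; warming in DMF also alkylates the hydrogen-bonded 2-hydroxyl.

Step 8
Reactants: 12 2,4-bis(benzyloxy)-5-bromobenzaldehyde
Product: 13 2,4-bis(benzyloxy)-5-methoxybenzaldehyde
Conditions: NaOMe, CuBr (10 mol %), EtOAc (cat.), MeOH–DMF, 110 °C
Reagents that add atoms: sodium methoxide, [Na+].[O-]C
Why: Ullmann-type copper-catalysed methanolysis of an aryl bromide, well known for bromo alkoxybenzaldehydes; the aldehyde has no α-hydrogen and is deactivated by its ortho and para alkoxy groups.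

Step 9
Reactants: 13 2,4-bis(benzyloxy)-5-methoxybenzaldehyde; 14 methyl methoxyacetate
Product: 16 (Z)-3-[2,4-bis(benzyloxy)-5-methoxyphenyl]-2-methoxyacrylic acid, via methyl (Z)-3-[2,4-bis(benzyloxy)-5-methoxyphenyl]-2-methoxyacrylate 15 (not isolated)
Conditions: NaOMe, MeOH–THF, reflux; then aq. NaOH, 60 °C; aq. HCl
Reagents that add atoms: sodium hydroxide, [Na+].[OH-]
Why: Claisen-type aldol condensation of the ester enolate with a non-enolisable aldehyde; E1cB loss of water gives the more stable Z alkene (aryl trans to the carboxyl), and saponification in the same flask gives the acid.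

Step 10
Reactants: 10 3,5-bis(benzyloxy)-4-methoxy-2-(trimethylsilyl)phenyl trifluoromethanesulfonate; 16 (Z)-3-[2,4-bis(benzyloxy)-5-methoxyphenyl]-2-methoxyacrylic acid
Product: 18 (Z)-1-[2,4-bis(benzyloxy)-6-hydroxy-3-methoxyphenyl]-3-[2,4-bis(benzyloxy)-5-methoxyphenyl]-2-methoxyprop-2-en-1-one, via 3,5-bis(benzyloxy)-4-methoxy-1,2-didehydrobenzene 17 (not isolated)
Conditions: CsF (4 equiv), THF (dilute), 125 °C, sealed tube
Reagents that add atoms: none
Why: Fluoride attacks silicon of 10 and triflate leaves, releasing the aryne 17. The carboxylate of 16 adds to the aryne carbon whose neighbour is C–H (future C8a), because this places the negative charge on the carbon next to the inductively withdrawing benzyloxy group (future C4a) and follows the distortion of a 3-alkoxyaryne. The aryl anion then attacks the adjacent ester carbonyl through a four-membered transition state (4-exo-trig), and the four-membered alkoxide opens with O–acyl cleavage, a 1,3 O-to-C acyl shift of the anionic Fries kind, so that O–C8a and C4a–C4 form in one operation. The closest known reaction type is the fluoride-induced insertion of arynes, 3-alkoxyarynes included, into the C–O bond of aromatic and α,β-unsaturated carboxylic acids to give o-hydroxyaryl ketones. No ring of the target closes and no stereocenter is made; the Z double bond takes no part and its geometry is erased in step 11. The step needs regioselectivity, which the C5 benzyloxy group secures, and acyl transfer in preference to protonation of the aryl anion, which the high temperature, the dilute aprotic medium and the lack of any other electrophile within reach should favour. Oxa-Michael closure of the product phenoxide is slowed by the donor methoxyl on the α-carbon, and any ring-closed material would be dehydrogenated to 19 in step 11.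

Step 11
Reactants: 18 (Z)-1-[2,4-bis(benzyloxy)-6-hydroxy-3-methoxyphenyl]-3-[2,4-bis(benzyloxy)-5-methoxyphenyl]-2-methoxyprop-2-en-1-one
Product: 19 5,7-bis(benzyloxy)-2-[2,4-bis(benzyloxy)-5-methoxyphenyl]-3,6-dimethoxy-4H-chromen-4-one
Conditions: I2 (10 mol %), DMSO, 120 °C
Reagents that add atoms: none
Why: Iodine-mediated oxidative cyclisation of a 2'-hydroxychalcone: 6-endo-trig attack of the phenol oxygen on the β-carbon, α-iodination and loss of HI, with DMSO reoxidising iodide; the α-carbon still carries the hydrogen needed for the dehydrogenation.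

Step 12
Reactants: 19 5,7-bis(benzyloxy)-2-[2,4-bis(benzyloxy)-5-methoxyphenyl]-3,6-dimethoxy-4H-chromen-4-one
Product: 20 7-(benzyloxy)-2-[2,4-bis(benzyloxy)-5-methoxyphenyl]-5-hydroxy-3,6-dimethoxy-4H-chromen-4-one
Conditions: MgBr2·OEt2 (3 equiv), toluene–Et2O, 80 °C; aq. HCl
Reagents that add atoms: none
Why: Chelation-directed debenzylation; magnesium bound between the C4 carbonyl and O5 activates only the peri benzyl ether toward SN2 attack by bromide, a known selective cleavage of aryl benzyl ethers ortho to a carbonyl group.

Step 13
Reactants: 20 7-(benzyloxy)-2-[2,4-bis(benzyloxy)-5-methoxyphenyl]-5-hydroxy-3,6-dimethoxy-4H-chromen-4-one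
Product: 21 7-(benzyloxy)-2-[2,4-bis(benzyloxy)-5-methoxyphenyl]-5-hydroxy-8-iodo-3,6-dimethoxy-4H-chromen-4-one
Conditions: NIS (1.05 equiv), DMF, 0 °C to rt, dark
Reagents that add atoms: N-iodosuccinimide, O=C1CCC(=O)N1I
Why: Electrophilic iodination of a phenol at its free para position; C8 is the only open carbon of ring A and is activated by O5, O7 and O1, whereas ring B is fully etherified, bonded to the electron-poor C2, and its most activated carbon is already substituted.

Step 14
Reactants: 21 7-(benzyloxy)-2-[2,4-bis(benzyloxy)-5-methoxyphenyl]-5-hydroxy-8-iodo-3,6-dimethoxy-4H-chromen-4-one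
Product: 22 7-(benzyloxy)-2-[2,4-bis(benzyloxy)-5-methoxyphenyl]-5-hydroxy-3,6,8-trimethoxy-4H-chromen-4-one
Conditions: NaOMe (excess), CuBr, MeOH–DMF, 110 °C; aq. HCl
Reagents that add atoms: sodium methoxide, [Na+].[O-]C
Why: Ullmann-type copper-mediated methanolysis of an aryl halide, known for 6- and 8-haloflavones bearing a free 5-hydroxyl; the 5-phenoxide shields the pyranone from methoxide, and ring opening with reclosure through O5 would only exchange C6 and C8 and lead to the same 22.

Step 15
Reactants: 22 7-(benzyloxy)-2-[2,4-bis(benzyloxy)-5-methoxyphenyl]-5-hydroxy-3,6,8-trimethoxy-4H-chromen-4-one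
Product: 23 2-(2,4-dihydroxy-5-methoxyphenyl)-5,7-dihydroxy-3,6,8-trimethoxy-4H-chromen-4-one (5,7,2',4'-tetrahydroxy-3,6,8,5'-tetramethoxyflavone)
Conditions: H2 (1 atm), Pd/C (10 wt %), THF–MeOH, rt, then work-up under argon
Reagents that add atoms: none
Why: Hydrogenolysis of three aryl benzyl ethers under neutral conditions; methyl ethers and the tetrasubstituted C2=C3 bond of the flavone are left intact.

## Compound list

1 | methyl 3,5-dihydroxy-4-methoxybenzoate | COC(=O)c1cc(O)c(OC)c(O)c1 | starting material
2 | methyl 3,5-bis(benzyloxy)-4-methoxybenzoate | COC(=O)c1cc(OCc2ccccc2)c(OC)c(OCc2ccccc2)c1 | intermediate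
3 | [3,5-bis(benzyloxy)-4-methoxyphenyl]methanol | OCc1cc(OCc2ccccc2)c(OC)c(OCc2ccccc2)c1 | intermediate
4 | 3,5-bis(benzyloxy)-4-methoxybenzaldehyde | O=Cc1cc(OCc2ccccc2)c(OC)c(OCc2ccccc2)c1 | intermediate
5 | 3,5-bis(benzyloxy)-4-methoxyphenyl formate | O=COc1cc(OCc2ccccc2)c(OC)c(OCc2ccccc2)c1 | intermediate
6 | 3,5-bis(benzyloxy)-4-methoxyphenol | Oc1cc(OCc2ccccc2)c(OC)c(OCc2ccccc2)c1 | intermediate
7 | 3,5-bis(benzyloxy)-2-bromo-4-methoxyphenol | Oc1cc(OCc2ccccc2)c(OC)c(OCc2ccccc2)c1Br | intermediate
8 | [3,5-bis(benzyloxy)-2-bromo-4-methoxyphenoxy]trimethylsilane | C[Si](C)(C)Oc1cc(OCc2ccccc2)c(OC)c(OCc2ccccc2)c1Br | intermediate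
9 | lithium 3,5-bis(benzyloxy)-4-methoxy-2-(trimethylsilyl)phenolate | [Li+].[O-]c1cc(OCc2ccccc2)c(OC)c(OCc2ccccc2)c1[Si](C)(C)C | intermediate
10 | 3,5-bis(benzyloxy)-4-methoxy-2-(trimethylsilyl)phenyl trifluoromethanesulfonate | COc1c(OCc2ccccc2)cc(OS(=O)(=O)C(F)(F)F)c([Si](C)(C)C)c1OCc1ccccc1 | intermediate
11 | 5-bromo-2,4-dihydroxybenzaldehyde | O=Cc1cc(Br)c(O)cc1O | starting material
12 | 2,4-bis(benzyloxy)-5-bromobenzaldehyde | O=Cc1cc(Br)c(OCc2ccccc2)cc1OCc1ccccc1 | intermediate
13 | 2,4-bis(benzyloxy)-5-methoxybenzaldehyde | COc1cc(C=O)c(OCc2ccccc2)cc1OCc1ccccc1 | intermediate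
14 | methyl methoxyacetate | COCC(=O)OC | starting material
15 | methyl (Z)-3-[2,4-bis(benzyloxy)-5-methoxyphenyl]-2-methoxyacrylate | COc1cc(/C=C(\OC)C(=O)OC)c(OCc2ccccc2)cc1OCc1ccccc1 | intermediate
16 | (Z)-3-[2,4-bis(benzyloxy)-5-methoxyphenyl]-2-methoxyacrylic acid | COc1cc(/C=C(\OC)C(=O)O)c(OCc2ccccc2)cc1OCc1ccccc1 | intermediate
17 | 3,5-bis(benzyloxy)-4-methoxy-1,2-didehydrobenzene (aryne) | COC1=C(OCc2ccccc2)C#CC=C1OCc1ccccc1 | intermediate
18 | (Z)-1-[2,4-bis(benzyloxy)-6-hydroxy-3-methoxyphenyl]-3-[2,4-bis(benzyloxy)-5-methoxyphenyl]-2-methoxyprop-2-en-1-one | COc1cc(/C=C(\OC)C(=O)c2c(O)cc(OCc3ccccc3)c(OC)c2OCc2ccccc2)c(OCc2ccccc2)cc1OCc1ccccc1 | intermediate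
19 | 5,7-bis(benzyloxy)-2-[2,4-bis(benzyloxy)-5-methoxyphenyl]-3,6-dimethoxy-4H-chromen-4-one | COc1cc(-c2oc3cc(OCc4ccccc4)c(OC)c(OCc4ccccc4)c3c(=O)c2OC)c(OCc2ccccc2)cc1OCc1ccccc1 | intermediate
20 | 7-(benzyloxy)-2-[2,4-bis(benzyloxy)-5-methoxyphenyl]-5-hydroxy-3,6-dimethoxy-4H-chromen-4-one | COc1cc(-c2oc3cc(OCc4ccccc4)c(OC)c(O)c3c(=O)c2OC)c(OCc2ccccc2)cc1OCc1ccccc1 | intermediate
21 | 7-(benzyloxy)-2-[2,4-bis(benzyloxy)-5-methoxyphenyl]-5-hydroxy-8-iodo-3,6-dimethoxy-4H-chromen-4-one | COc1cc(-c2oc3c(I)c(OCc4ccccc4)c(OC)c(O)c3c(=O)c2OC)c(OCc2ccccc2)cc1OCc1ccccc1 | intermediate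
22 | 7-(benzyloxy)-2-[2,4-bis(benzyloxy)-5-methoxyphenyl]-5-hydroxy-3,6,8-trimethoxy-4H-chromen-4-one | COc1cc(-c2oc3c(OC)c(OCc4ccccc4)c(OC)c(O)c3c(=O)c2OC)c(OCc2ccccc2)cc1OCc1ccccc1 | intermediate
23 | 2-(2,4-dihydroxy-5-methoxyphenyl)-5,7-dihydroxy-3,6,8-trimethoxy-4H-chromen-4-one | COc1cc(-c2oc3c(OC)c(O)c(OC)c(O)c3c(=O)c2OC)c(O)cc1O | target

## Step count and risk

Total: 15 steps. Longest linear sequence: 12 steps (steps 1 to 6, then 10 to 15); the ring B branch contributes steps 7 to 9.

**Step 10 (key step).** The most likely failure is protonation of the aryl anion before it reaches the carbonyl, which ends in simple O-arylation of the acid. Further arylation of the product phenoxide by a second aryne is the next concern. Fallback: the C4a–C4 bond is made by an anionic Fries rearrangement triggered by halogen–metal exchange. The route is left at 7 and 16, which are esterified (EDC·HCl, DMAP, CH2Cl2) to 3,5-bis(benzyloxy)-2-bromo-4-methoxyphenyl (Z)-3-[2,4-bis(benzyloxy)-5-methoxyphenyl]-2-methoxyacrylate F1. Treatment with n-BuLi in THF at −100 °C exchanges bromine for lithium at the carbon that becomes C4a, the aryllithium takes over the neighbouring acyl group, and the route is rejoined at 18.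

**Step 14.** Reductive loss of iodine may compete with methoxylation at the doubly flanked C8; this only returns 20, but it would limit conversion. Fallback: the route is left at 20, which also bypasses step 13. Elbs persulfate oxidation (K2S2O8, aq. KOH–pyridine, 0 °C to rt) attacks the position para to the 5-hydroxyl and gives potassium 7-(benzyloxy)-2-[2,4-bis(benzyloxy)-5-methoxyphenyl]-5-hydroxy-3,6-dimethoxy-4-oxo-4H-chromen-8-yl sulfate F2. Acid hydrolysis (aq. HCl, Na2SO3, 80 °C) gives 7-(benzyloxy)-2-[2,4-bis(benzyloxy)-5-methoxyphenyl]-5,8-dihydroxy-3,6-dimethoxy-4H-chromen-4-one F3. Methylation with one equivalent of dimethyl sulfate and K2CO3 in acetone alkylates the 8-hydroxyl and leaves the chelated 5-hydroxyl, rejoining the route at 22.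

**Step 11.** Hydrogen iodide formed at 120 °C may remove benzyl groups, or iodination of the electron-rich rings may outrun the dehydrogenation. Fallback: closure and oxidation are separated. The route is left at 18, which is cyclised by oxa-Michael addition (NaOAc, EtOH, reflux) to 5,7-bis(benzyloxy)-2-[2,4-bis(benzyloxy)-5-methoxyphenyl]-3,6-dimethoxychroman-4-one F4 (racemic mixture of 2,3-diastereomers). Dehydrogenation with DDQ in dioxane at reflux rejoins the route at 19.

**Step 12.** Debenzylation may not stop at O5, or the C3 methoxyl, which can also chelate with the carbonyl, may be cleaved. Fallback: all benzyl groups are removed and three are put back. The route is left at 19, which is hydrogenolysed (H2, Pd/C, THF–MeOH) to 2-(2,4-dihydroxy-5-methoxyphenyl)-5,7-dihydroxy-3,6-dimethoxy-4H-chromen-4-one F5. Benzylation with three equivalents of benzyl bromide and K2CO3 in acetone spares the hydrogen-bonded 5-hydroxyl, the least nucleophilic one, and rejoins the route at 20.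

**Step 9.** Enolate addition to the electron-rich, ortho-substituted aldehyde may be slow, so that self-condensation of 14 or a stalled aldol adduct takes over. Fallback: the double bond is made by Horner–Wadsworth–Emmons olefination. The route is left at 13, which is treated with methyl 2-(dimethoxyphosphoryl)-2-methoxyacetate and NaH in THF to give 15. Saponification (aq. NaOH) rejoins the route at 16. No compound outside the list is formed (entry F0 below). A mixture of alkene isomers would be acceptable because the geometry is lost in step 11.

## Further compounds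

F1 | step 10 | 3,5-bis(benzyloxy)-2-bromo-4-methoxyphenyl (Z)-3-[2,4-bis(benzyloxy)-5-methoxyphenyl]-2-methoxyacrylate | COc1cc(/C=C(\OC)C(=O)Oc2cc(OCc3ccccc3)c(OC)c(OCc3ccccc3)c2Br)c(OCc2ccccc2)cc1OCc1ccccc1
F2 | step 14 | potassium 7-(benzyloxy)-2-[2,4-bis(benzyloxy)-5-methoxyphenyl]-5-hydroxy-3,6-dimethoxy-4-oxo-4H-chromen-8-yl sulfate | COc1cc(-c2oc3c(OS(=O)(=O)[O-])c(OCc4ccccc4)c(OC)c(O)c3c(=O)c2OC)c(OCc2ccccc2)cc1OCc1ccccc1.[K+]
F3 | step 14 | 7-(benzyloxy)-2-[2,4-bis(benzyloxy)-5-methoxyphenyl]-5,8-dihydroxy-3,6-dimethoxy-4H-chromen-4-one | COc1cc(-c2oc3c(O)c(OCc4ccccc4)c(OC)c(O)c3c(=O)c2OC)c(OCc2ccccc2)cc1OCc1ccccc1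
F4 | step 11 | 5,7-bis(benzyloxy)-2-[2,4-bis(benzyloxy)-5-methoxyphenyl]-3,6-dimethoxychroman-4-one (racemic mixture of 2,3-diastereomers) | COc1cc(C2Oc3cc(OCc4ccccc4)c(OC)c(OCc4ccccc4)c3C(=O)C2OC)c(OCc2ccccc2)cc1OCc1ccccc1
F5 | step 12 | 2-(2,4-dihydroxy-5-methoxyphenyl)-5,7-dihydroxy-3,6-dimethoxy-4H-chromen-4-one | COc1cc(-c2oc3cc(O)c(OC)c(O)c3c(=O)c2OC)c(O)cc1O
F0 | step 9 | none | none
A1 | alternative 1 | 5,7-bis(benzyloxy)-2-[2-(benzyloxy)-4-hydroxy-5-methoxyphenyl]-3,6,8-trimethoxychroman-4-one (racemic mixture of 2,3-diastereomers) | COc1cc(C2Oc3c(OC)c(OCc4ccccc4)c(OC)c(OCc4ccccc4)c3C(=O)C2OC)c(OCc2ccccc2)cc1O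
A2 | alternative 1 | 1-[4,6-bis(benzyloxy)-2-hydroxy-3,5-dimethoxyphenyl]-3-[2-(benzyloxy)-4-hydroxy-5-methoxyphenyl]-2-methoxypropan-1-one (racemic) | COc1cc(CC(OC)C(=O)c2c(O)c(OC)c(OCc3ccccc3)c(OC)c2OCc2ccccc2)c(OCc2ccccc2)cc1O
A3 | alternative 2 | (Z)-3-[2,4-bis(benzyloxy)-5-methoxyphenyl]-2-methoxy-1-(2,4,6-trihydroxy-3,5-dimethoxyphenyl)prop-2-en-1-one | COc1cc(/C=C(\OC)C(=O)c2c(O)c(OC)c(O)c(OC)c2O)c(OCc2ccccc2)cc1OCc1ccccc1
A4 | alternative 2 | methyl (Z)-9-[2,4-bis(benzyloxy)-5-methoxyphenyl]-2,4,8-trimethoxy-3,5,7-trioxonon-8-enoate (mixture of stereoisomers at C2 and C4) | COC(=O)C(OC)C(=O)C(OC)C(=O)CC(=O)/C(OC)=C/c1cc(OC)c(OCc2ccccc2)cc1OCc1ccccc1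
A5 | alternative 3 | 7-(benzyloxy)-2-[2,4-bis(benzyloxy)-5-methoxyphenyl]-5-bromo-3,6,8-trimethoxy-4H-chromen-4-one | COc1cc(-c2oc3c(OC)c(OCc4ccccc4)c(OC)c(Br)c3c(=O)c2OC)c(OCc2ccccc2)cc1OCc1ccccc1
A6 | alternative 3 | 1-[4-(benzyloxy)-2,6-dibromo-3,5-dimethoxyphenyl]-3-[2,4-bis(benzyloxy)-5-methoxyphenyl]-2-methoxypropane-1,3-dione | COc1cc(C(=O)C(OC)C(=O)c2c(Br)c(OC)c(OCc3ccccc3)c(OC)c2Br)c(OCc2ccccc2)cc1OCc1ccccc1
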